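**Plan**

- Retrosynthesis: the O1–C2 and C4–C4a bonds of the upper pyran ring are cut together, giving pyrogallol and a lower flavan that carries a 3-(4-hydroxyphenyl)allyl alcohol on C-6. Further cuts are the C-6–carbinol bond (aryllithium + cinnamaldehyde), O1–C2 of the lower pyran ring (Mitsunobu), its C-3/C-4 diol (osmylation of a Z-alkene) and the ynone (acyl Sonogashira).
- Forward order: lower ring A from 2,3,4-trihydroxybenzaldehyde → aryl alkyne → ynone → Z-allylic silyl ether → diol acetonide → lower pyran ring → allyl chain with ring B → upper ring C and a new ring A from pyrogallol in one operation → ketal hydrolysis and hydrogenolysis.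
- Stereochemistry: lower C-2 from an oxazaborolidine reduction followed by Mitsunobu inversion; lower C-3 and C-4 from syn-dihydroxylation of the Z-alkene anti to the allylic silyloxy group; upper C-4 from a chiral phosphoric acid; upper C-2 (2,4-trans) from the substrate during ring closure.
- Enabling feature: the free para-hydroxyl of upper ring B is conjugated through C-2, C-3 and C-4, so this chain can exist as a vinylogous para-quinone methide, electrophilic first at C-4 and, after tautomerisation, at C-2. In pyrogallol the nucleophilic ring carbon (future C-4a, para to the 7-hydroxyl) and the hydroxyl that becomes O-1 sit on adjacent atoms.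

Key step: step 15

Assumption: the enantiomer of TRIP, i.e. 3,3'-bis(2,4,6-triisopropylphenyl)-1,1'-binaphthalene-2,2'-diyl hydrogen phosphate, is chosen so that step 15 leads to the 4S centre of the target.

**Route**

Step 1
Reactants: 1 2,3,4-trihydroxybenzaldehyde
Product: 2 3,4-bis(benzyloxy)-2-hydroxybenzaldehyde
Conditions: BnBr (2.1 equiv), K2CO3 (2.1 equiv), DMF, rt
Reagents that add atoms: benzyl bromide BrCc1ccccc1
Why: Williamson etherification; the 4- and 3-hydroxyls should be alkylated, while the 2-hydroxyl, hydrogen-bonded to the formyl group, is the least nucleophilic and should stay free.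

Step 2
Reactants: 2 3,4-bis(benzyloxy)-2-hydroxybenzaldehyde
Product: 3 3,4-bis(benzyloxy)-5-bromo-2-hydroxybenzaldehyde
Conditions: NBS (1.05 equiv), MeCN, 0 °C
Reagents that add atoms: N-bromosuccinimide O=C1CCC(=O)N1Br
Why: electrophilic aromatic bromination; C-5 is para to the free hydroxyl and ortho to the 4-benzyloxy group, whereas C-6 is ortho to the formyl group and para only to the twisted 3-benzyloxy group.

Step 3
Reactants: 3 3,4-bis(benzyloxy)-5-bromo-2-hydroxybenzaldehyde
Product: 4 3,4-bis(benzyloxy)-5-bromo-2-(tert-butyldimethylsilyloxy)benzaldehyde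
Conditions: TBSCl, imidazole, DMF, rt
Reagents that add atoms: tert-butyldimethylsilyl chloride CC(C)(C)[Si](C)(C)Cl
Why: phenol silylation; the silyl ether masks the future ring oxygen and is later removed by fluoride together with the carbinol silyl ether.

Step 4
Reactants: 4 3,4-bis(benzyloxy)-5-bromo-2-(tert-butyldimethylsilyloxy)benzaldehyde
Product: 5 [2,3-bis(benzyloxy)-4-bromo-6-ethynylphenoxy](tert-butyl)dimethylsilane
Conditions: Me3SiCHN2, LiN(iPr)2, THF, −78 → 0 °C; aq NH4Cl
Reagents that add atoms: trimethylsilyldiazomethane C[Si](C)(C)C=[N+]=[N-]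
Why: Colvin rearrangement (addition of lithiated trimethylsilyldiazomethane, Peterson elimination, loss of N2 and 1,2-hydrogen shift of the alkylidene carbene); the amide base at −78 °C should leave the aryl bromide and the aryl silyl ether untouched.

Step 5
Reactants: 5 [2,3-bis(benzyloxy)-4-bromo-6-ethynylphenoxy](tert-butyl)dimethylsilane; 6 4-(benzyloxy)benzoyl chloride
Product: 7 1-[4-(benzyloxy)phenyl]-3-[3,4-bis(benzyloxy)-5-bromo-2-(tert-butyldimethylsilyloxy)phenyl]prop-2-yn-1-one
Conditions: PdCl2(PPh3)2 (2 mol%), CuI (4 mol%), Et3N, THF, rt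
Reagents that add atoms: none
Why: acyl Sonogashira coupling; the acid chloride should add oxidatively at room temperature much faster than the hindered, electron-rich aryl bromide.

Step 6
Reactants: 7 1-[4-(benzyloxy)phenyl]-3-[3,4-bis(benzyloxy)-5-bromo-2-(tert-butyldimethylsilyloxy)phenyl]prop-2-yn-1-one
Product: 8 (S)-1-[4-(benzyloxy)phenyl]-3-[3,4-bis(benzyloxy)-5-bromo-2-(tert-butyldimethylsilyloxy)phenyl]prop-2-yn-1-ol
Conditions: (S)-Me-CBS oxazaborolidine (20 mol%), BH3·SMe2, THF, −30 °C; MeOH quench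
Reagents that add atoms: none
Why: Corey–Bakshi–Shibata reduction; the aryl group acts as the large and the linear alkynyl group as the small substituent, so the (S)-catalyst should give the S carbinol.

Step 7
Reactants: 8 (S)-1-[4-(benzyloxy)phenyl]-3-[3,4-bis(benzyloxy)-5-bromo-2-(tert-butyldimethylsilyloxy)phenyl]prop-2-yn-1-ol
Product: 9 (S)-{[1-[4-(benzyloxy)phenyl]-3-[3,4-bis(benzyloxy)-5-bromo-2-(tert-butyldimethylsilyloxy)phenyl]prop-2-yn-1-yl]oxy}(tert-butyl)dimethylsilane
Conditions: TBSCl, imidazole, DMF, rt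
Reagents that add atoms: tert-butyldimethylsilyl chloride CC(C)(C)[Si](C)(C)Cl
Why: silylation of the secondary alcohol; this ether is the allylic alkoxy group that directs step 9 and keeps the C-2 oxygen distinct from the two hydroxyls introduced there.

Step 8
Reactants: 9 (S)-bis-silyl ether of the propargylic alcohol
Product: 10 (1R,2Z)-1-[4-(benzyloxy)phenyl]-3-[3,4-bis(benzyloxy)-5-bromo-2-(tert-butyldimethylsilyloxy)phenyl]-1-(tert-butyldimethylsilyloxy)prop-2-ene (same spatial arrangement at C-1 as in 9)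
Conditions: H2 (1 atm), Pd/CaCO3 poisoned with Pb(OAc)2, quinoline, EtOAc, rt
Reagents that add atoms: none
Why: Lindlar semihydrogenation; syn addition of hydrogen should give the Z-alkene, and the poisoned catalyst should not cleave benzyl ethers or the aryl bromide.

Step 9
Reactants: 10 (1R,2Z)-alkene bis-silyl ether
Product: 11 (1R,2R,3S)-3-[4-(benzyloxy)phenyl]-1-[3,4-bis(benzyloxy)-5-bromo-2-(tert-butyldimethylsilyloxy)phenyl]-3-(tert-butyldimethylsilyloxy)propane-1,2-diol (all three oxygens erythro)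
Conditions: OsO4 (5 mol%), NMO (2 equiv), acetone–H2O (8:1), rt
Reagents that add atoms: osmium tetroxide O=[Os](=O)(=O)=O; N-methylmorpholine N-oxide C[N+]1([O-])CCOCC1; water O
Why: Upjohn syn-dihydroxylation; the Z geometry fixes the two new hydroxyls erythro (cis in the later ring), and with the allylic C–H eclipsing the alkene to avoid 1,3-allylic strain the oxidant should add anti to the silyloxy group (the empirical rule for osmylation of allylic ethers), setting the middle carbon erythro to the silyloxy carbon.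

Step 10
Reactants: 11 (1R,2R,3S)-diol
Product: 12 (4R,5R)-4-[3,4-bis(benzyloxy)-5-bromo-2-(tert-butyldimethylsilyloxy)phenyl]-5-{(S)-[4-(benzyloxy)phenyl](tert-butyldimethylsilyloxy)methyl}-2,2-dimethyl-1,3-dioxolane (cis-dioxolane)
Conditions: Me2C(OMe)2, PPTS (cat.), CH2Cl2, rt
Reagents that add atoms: 2,2-dimethoxypropane COC(C)(C)OC
Why: acid-catalysed transketalisation; only the two new hydroxyls are free, and the erythro diol closes to the cis-dioxolane.

Step 11
Reactants: 12 cis-dioxolane bis-silyl ether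
Product: 13 (S)-[4-(benzyloxy)phenyl]{(4S,5R)-5-[3,4-bis(benzyloxy)-5-bromo-2-hydroxyphenyl]-2,2-dimethyl-1,3-dioxolan-4-yl}methanol (spatial arrangement unchanged from 12)
Conditions: Bu4NF (2.5 equiv), THF, 0 °C → rt; aq NH4Cl
Reagents that add atoms: none
Why: fluoride cleavage of the aryl and the secondary silyl ether in one operation; ketal, benzyl ethers and aryl bromide are inert to fluoride.

Step 12
Reactants: 13 phenol–carbinol acetonide
Product: 14 (2R,3S,4R)-7,8-bis(benzyloxy)-2-[4-(benzyloxy)phenyl]-6-bromo-3,4-(isopropylidenedioxy)chromane (2,3-cis-3,4-cis; the C-3 descriptor differs from that of the free diol only because of the ketal, the spatial arrangement being that of the 2R,3R,4R diol; its chroman-6-yl group is written LU below)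
Conditions: PPh3, DIAD, THF, 0 °C → rt
Reagents that add atoms: none
Why: intramolecular Mitsunobu etherification; the phenol should displace the benzylic oxyphosphonium group in a 6-exo-tet SN2 process with inversion, turning the S carbinol into R-configured C-2 with the aryl group cis to the C-3 oxygen.

Step 13
Reactants: 15 (E)-3-(4-hydroxyphenyl)prop-2-enal
Product: 16 (E)-3-[4-(tert-butyldimethylsilyloxy)phenyl]prop-2-enal
Conditions: TBSCl, imidazole, CH2Cl2, rt
Reagents that add atoms: tert-butyldimethylsilyl chloride CC(C)(C)[Si](C)(C)Cl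
Why: phenol silylation, so that the aldehyde tolerates the aryllithium of step 14.

Step 14
Reactants: 14 LU–Br (bromoflavan acetonide); 16 (E)-3-[4-(tert-butyldimethylsilyloxy)phenyl]prop-2-enal
Product: 19 (1RS,2E)-3-(4-hydroxyphenyl)-1-LU-prop-2-en-1-ol, via aryllithium 17 (not isolated), via lithium alkoxide silyl ether 18 (not isolated)
Conditions: n-BuLi (1.05 equiv), THF, −78 °C; 16, −78 °C; then Bu4NF (1.2 equiv), 0 °C; cold aq NH4Cl; product used without chromatography
Reagents that add atoms: none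
Why: bromine–lithium exchange, 1,2-addition of the aryllithium to the enal and fluoride cleavage of the aryl silyl ether in one pot; the carbinol centre is formed without control because step 15 destroys it.

Step 15
Reactants: 19 (1RS,2E)-3-(4-hydroxyphenyl)-1-LU-prop-2-en-1-ol; 20 pyrogallol (benzene-1,2,3-triol)
Product: 23 2-(4-hydroxyphenyl)-4-LU-chromane-7,8-diol (2,4-trans; both new centres as in the target), via vinylogous para-quinone methide 21 (not isolated), via styrene adduct 22 (not isolated)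
Conditions: TRIP (10 mol%, antipode giving the upper C-4 configuration of 23), pyrogallol (5 equiv), 5 Å molecular sieves, CH2Cl2–EtOAc (9:1), Ar, −20 → 0 °C
Reagents that add atoms: none
Why: Proposed new method: the acid should dehydrate the doubly activated carbinol of 19 to the vinylogous para-quinone methide 21, which stays hydrogen-bonded through its ring B oxygen to the phosphate while the phosphoryl oxygen binds a pyrogallol hydroxyl; C-4 of pyrogallol (ortho to one hydroxyl and para to another) then adds to the far terminus (1,8-addition) to give styrene 22, and protonation of 22 at the carbon next to the new centre regenerates a quinone methide onto whose benzylic carbon the neighbouring phenolic oxygen closes. The closest known reactions are the chiral phosphoric acid-catalysed Friedel–Crafts additions of phenols and naphthols to para-quinone methides formed in situ from para-hydroxybenzyl alcohols (including 1,8-additions to alkynyl analogues) and the Brønsted acid-catalysed formal (3+3) annulation of phenols with 1,3-diarylallyl alcohols to 2,4-diarylchromans (Friedel–Crafts allylation, then hydroalkoxylation); the enantioselective merger of the two on an alkenyl quinone methide is what is new. The pyran ring (upper ring C) closes by a 6-exo-trig oxa-1,6-addition of O-1 to C-2, the acceptor double bond lying outside the new ring. C-4 is set in the C–C bond formation by the chiral phosphate, which holds both partners and exposes one face of the planar terminus; C-2 is set in the ring closure by the substrate, a chair-like transition state placing ring B equatorial and the ortho-substituted lower-unit aryl group at C-4 pseudo-axial (away from H-5), which corresponds to the 2,4-trans isomer. The step needs 1,8- over 1,6-addition, C- over O-alkylation, a single annulation and closure by the pyrogallol oxygen only: the free para-hydroxyl makes ring B the stronger donor, so attack at the far terminus keeps the hydroxystyrene conjugation (the benzyl ethers on O-7 and O-8 of the lower unit are twisted out of conjugation and weaken that aryl group as a donor), O-alkylation is reversible under the acid, pyrogallol is used in excess, and the benzyl ether on O-7 of the lower unit removes the only other oxygen that could close a six-membered ring.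

Step 16
Reactants: 23 2-(4-hydroxyphenyl)-4-LU-chromane-7,8-diol
Product: 24 6-[7,8-dihydroxy-2-(4-hydroxyphenyl)chroman-4-yl]-7,8-bis(benzyloxy)-2-[4-(benzyloxy)phenyl]chromane-3,4-diol (all five stereocentres as in the target)
Conditions: AcOH–H2O (4:1), 40 °C
Reagents that add atoms: none
Why: acid-catalysed hydrolysis of the isopropylidene ketal; oxocarbenium formation at the ketal carbon should be faster than ionisation of the benzylic C-4–O bond of the still benzylated lower unit, so the cis-diol should be released with retention.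

Step 17
Reactants: 24 tri-O-benzyl diol
Product: 25 (2R,3R,4R)-6-[(2S,4S)-7,8-dihydroxy-2-(4-hydroxyphenyl)chroman-4-yl]-2-(4-hydroxyphenyl)chromane-3,4,7,8-tetrol (target)
Conditions: H2 (1 atm), Pd(OH)2/C, THF–MeOH, rt
Reagents that add atoms: none
Why: hydrogenolysis of the three aryl benzyl ethers under neutral conditions, as in proanthocyanidin syntheses; the cyclic benzylic ethers and the benzylic 4-hydroxyl should be cleaved much more slowly.

**Compound list**

1 | 2,3,4-trihydroxybenzaldehyde | O=Cc1ccc(O)c(O)c1O | starting material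
2 | 3,4-bis(benzyloxy)-2-hydroxybenzaldehyde | O=Cc1ccc(OCc2ccccc2)c(OCc2ccccc2)c1O | intermediate
3 | 3,4-bis(benzyloxy)-5-bromo-2-hydroxybenzaldehyde | O=Cc1cc(Br)c(OCc2ccccc2)c(OCc2ccccc2)c1O | intermediate
4 | 3,4-bis(benzyloxy)-5-bromo-2-(tert-butyldimethylsilyloxy)benzaldehyde | O=Cc1cc(Br)c(OCc2ccccc2)c(OCc2ccccc2)c1O[Si](C)(C)C(C)(C)C | intermediate
5 | [2,3-bis(benzyloxy)-4-bromo-6-ethynylphenoxy](tert-butyl)dimethylsilane | C#Cc1cc(Br)c(OCc2ccccc2)c(OCc2ccccc2)c1O[Si](C)(C)C(C)(C)C | intermediate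
6 | 4-(benzyloxy)benzoyl chloride | O=C(Cl)c1ccc(OCc2ccccc2)cc1 | starting material
7 | 1-[4-(benzyloxy)phenyl]-3-[3,4-bis(benzyloxy)-5-bromo-2-(tert-butyldimethylsilyloxy)phenyl]prop-2-yn-1-one | O=C(C#Cc1cc(Br)c(OCc2ccccc2)c(OCc2ccccc2)c1O[Si](C)(C)C(C)(C)C)c1ccc(OCc2ccccc2)cc1 | intermediate
8 | (S)-propargylic alcohol from 7 | O[C@@H](c1ccc(OCc2ccccc2)cc1)C#Cc1cc(Br)c(OCc2ccccc2)c(OCc2ccccc2)c1O[Si](C)(C)C(C)(C)C | intermediate
9 | (S)-O-tert-butyldimethylsilyl ether of 8 | CC(C)(C)[Si](C)(C)O[C@@H](c1ccc(OCc2ccccc2)cc1)C#Cc1cc(Br)c(OCc2ccccc2)c(OCc2ccccc2)c1O[Si](C)(C)C(C)(C)C | intermediate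
10 | (1R,2Z)-alkene from 9 | CC(C)(C)[Si](C)(C)O[C@@H](c1ccc(OCc2ccccc2)cc1)/C=C\c1cc(Br)c(OCc2ccccc2)c(OCc2ccccc2)c1O[Si](C)(C)C(C)(C)C | intermediate
11 | (1R,2R,3S)-3-[4-(benzyloxy)phenyl]-1-[3,4-bis(benzyloxy)-5-bromo-2-(tert-butyldimethylsilyloxy)phenyl]-3-(tert-butyldimethylsilyloxy)propane-1,2-diol | CC(C)(C)[Si](C)(C)O[C@@H](c1ccc(OCc2ccccc2)cc1)[C@H](O)[C@H](O)c1cc(Br)c(OCc2ccccc2)c(OCc2ccccc2)c1O[Si](C)(C)C(C)(C)C | intermediate
12 | (4R,5R)-cis-dioxolane (acetonide) of 11 | CC(C)(C)[Si](C)(C)O[C@@H](c1ccc(OCc2ccccc2)cc1)[C@@H]3OC(C)(C)O[C@@H]3c1cc(Br)c(OCc2ccccc2)c(OCc2ccccc2)c1O[Si](C)(C)C(C)(C)C | intermediate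
13 | (S)-[4-(benzyloxy)phenyl]{(4S,5R)-5-[3,4-bis(benzyloxy)-5-bromo-2-hydroxyphenyl]-2,2-dimethyl-1,3-dioxolan-4-yl}methanol | O[C@@H](c1ccc(OCc2ccccc2)cc1)[C@@H]3OC(C)(C)O[C@@H]3c1cc(Br)c(OCc2ccccc2)c(OCc2ccccc2)c1O | intermediate
14 | (2R,3S,4R)-7,8-bis(benzyloxy)-2-[4-(benzyloxy)phenyl]-6-bromo-3,4-(isopropylidenedioxy)chromane, all-cis (LU–Br) | Brc1cc2c(c(OCc3ccccc3)c1OCc1ccccc1)O[C@H](c1ccc(OCc3ccccc3)cc1)[C@@H]1OC(C)(C)O[C@H]21 | intermediate
15 | (E)-3-(4-hydroxyphenyl)prop-2-enal | O=C/C=C/c1ccc(O)cc1 | starting material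
16 | (E)-3-[4-(tert-butyldimethylsilyloxy)phenyl]prop-2-enal | O=C/C=C/c1ccc(O[Si](C)(C)C(C)(C)C)cc1 | intermediate
17 | LU–Li (aryllithium from 14) | [Li]c1cc2c(c(OCc3ccccc3)c1OCc1ccccc1)O[C@H](c1ccc(OCc3ccccc3)cc1)[C@@H]1OC(C)(C)O[C@H]21 | intermediate (not isolated)
18 | lithium alkoxide of (E)-1-LU-3-[4-(tert-butyldimethylsilyloxy)phenyl]prop-2-en-1-ol, both carbinol epimers | [Li]OC(/C=C/c1ccc(O[Si](C)(C)C(C)(C)C)cc1)c1cc2c(c(OCc3ccccc3)c1OCc1ccccc1)O[C@H](c1ccc(OCc3ccccc3)cc1)[C@@H]1OC(C)(C)O[C@H]21 | intermediate (not isolated)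
19 | (1RS,2E)-3-(4-hydroxyphenyl)-1-LU-prop-2-en-1-ol, both carbinol epimers | OC(/C=C/c1ccc(O)cc1)c1cc2c(c(OCc3ccccc3)c1OCc1ccccc1)O[C@H](c1ccc(OCc3ccccc3)cc1)[C@@H]1OC(C)(C)O[C@H]21 | intermediate
20 | pyrogallol (benzene-1,2,3-triol) | Oc1cccc(O)c1O | starting material
21 | 4-[(2E)-3-LU-prop-2-en-1-ylidene]cyclohexa-2,5-dien-1-one | O=C1C=CC(=C/C=C/c2cc3c(c(OCc4ccccc4)c2OCc2ccccc2)O[C@H](c2ccc(OCc4ccccc4)cc2)[C@@H]2OC(C)(C)O[C@H]32)C=C1 | intermediate (not isolated)
22 | 4-[(2E)-3-(4-hydroxyphenyl)-1-LU-prop-2-en-1-yl]benzene-1,2,3-triol, C-1 configured as upper C-4 of the target | Oc1ccc(/C=C/[C@@H](c2cc3c(c(OCc4ccccc4)c2OCc2ccccc2)O[C@H](c2ccc(OCc4ccccc4)cc2)[C@@H]2OC(C)(C)O[C@H]32)c2ccc(O)c(O)c2O)cc1 | intermediate (not isolated)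
23 | 2-(4-hydroxyphenyl)-4-LU-chromane-7,8-diol, 2,4-trans, new centres as in the target | Oc1ccc([C@@H]2C[C@@H](c3cc4c(c(OCc5ccccc5)c3OCc3ccccc3)O[C@H](c3ccc(OCc5ccccc5)cc3)[C@@H]3OC(C)(C)O[C@H]43)c3ccc(O)c(O)c3O2)cc1 | intermediate
24 | 7′,8′,4″-tri-O-benzyl ether of the target (free cis-3,4-diol; benzyl groups on the lower unit only) | Oc1ccc([C@@H]2C[C@@H](c3cc4c(c(OCc5ccccc5)c3OCc3ccccc3)O[C@H](c3ccc(OCc5ccccc5)cc3)[C@H](O)[C@@H]4O)c3ccc(O)c(O)c3O2)cc1 | intermediate
25 | (2R,3R,4R)-6-[(2S,4S)-7,8-dihydroxy-2-(4-hydroxyphenyl)chroman-4-yl]-2-(4-hydroxyphenyl)chromane-3,4,7,8-tetrol | Oc1ccc([C@@H]2C[C@@H](c3cc4c(c(O)c3O)O[C@H](c3ccc(O)cc3)[C@H](O)[C@@H]4O)c3ccc(O)c(O)c3O2)cc1 | target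

**Step count and risks**

Total steps: 17. Longest linear sequence: 16 steps (steps 1–12 and 14–17; step 13 prepares the side-chain aldehyde).

Steps most likely to fail:

1. Step 15 (Proposed new method). What may go wrong: addition at the ring B benzylic carbon (1,6) in place of the far terminus, which would lead to the chroman with the two aryl groups exchanged; insufficient facial discrimination at C-4 by the phosphate; ring closure to the 2,4-cis isomer; or oligomerisation through a second alkylation of the electron-rich product. Fallback using known reactions only, setting out from 14 and 2 and rejoining the route at 25: Miyaura borylation of 14 (B2pin2, PdCl2(dppf), KOAc, dioxane) should give the pinacol boronate of the lower unit F1. Claisen–Schmidt condensation of 2 with 1-[4-(benzyloxy)phenyl]ethanone (KOH, EtOH) should give the (E)-enone F2. Rhodium-catalysed asymmetric conjugate addition of F1 to F2 ([RhCl(C2H4)2]2, the BINAP enantiomer that delivers the 4S centre, KOH, dioxane–H2O) should give the β,β-diaryl ketone F3 and sets C-4 by catalyst control. Corey–Bakshi–Shibata reduction ((S)-Me-CBS, BH3·SMe2) should give the R carbinol F4, and Mitsunobu cyclisation (PPh3, DIAD) closes the pyran ring with inversion to the benzylated 2,4-trans chroman F5. The conditions of step 16 then give the diol F6, and hydrogenolysis as in step 17 gives 25.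

2. Step 12. What may go wrong: ionisation of the para-benzyloxybenzylic oxyphosphonium intermediate before displacement, with loss of stereochemical integrity at C-2 or elimination. Fallback, setting out from 13 and rejoining at 14: oxidation of the benzylic alcohol with MnO2 (CH2Cl2) should give the hydroxy ketone F7, which is in equilibrium with its cyclic hemiketal. Reductive etherification (Et3SiH, BF3·OEt2, CH2Cl2, −78 °C) then proceeds through the cyclic oxocarbenium ion, to which hydride should add on the convex face, anti to the cis-fused dioxolane, leaving the aryl group cis to the C-3 oxygen as in 14.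

3. Step 9. What may go wrong: slow osmylation of the congested Z-alkene and poor facial selectivity, with addition syn to the silyloxy group. Fallback, setting out from 8 and rejoining at 11, replacing substrate control by reagent control: trans-reduction of the propargylic alcohol (NaAlH2(OCH2CH2OMe)2, THF, 0 °C) should give the (1R,2E)-allylic alcohol F8. Sharpless epoxidation with the matched tartrate (Ti(OiPr)4, L-(+)-diisopropyl tartrate, t-BuOOH, 4 Å molecular sieves, CH2Cl2, −20 °C) should give the erythro trans-epoxy alcohol F9. Silylation (TBSCl, imidazole) gives the silyl ether F10, and acid-catalysed hydrolytic opening at the benzylic carbon with inversion (dilute HClO4, aqueous THF, 0 °C) should give 11.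

**Further compounds**

F1 | step 15 | 2-LU-4,4,5,5-tetramethyl-1,3,2-dioxaborolane | CC1(C)OB(OC1(C)C)c1cc2c(c(OCc3ccccc3)c1OCc1ccccc1)O[C@H](c1ccc(OCc3ccccc3)cc1)[C@@H]1OC(C)(C)O[C@H]21
F2 | step 15 | (E)-1-[4-(benzyloxy)phenyl]-3-[3,4-bis(benzyloxy)-2-hydroxyphenyl]prop-2-en-1-one | O=C(/C=C/c1ccc(OCc2ccccc2)c(OCc2ccccc2)c1O)c1ccc(OCc2ccccc2)cc1
F3 | step 15 | 1-[4-(benzyloxy)phenyl]-3-[3,4-bis(benzyloxy)-2-hydroxyphenyl]-3-LU-propan-1-one, C-3 configured as upper C-4 of 25 | O=C(C[C@@H](c1cc2c(c(OCc3ccccc3)c1OCc1ccccc1)O[C@H](c1ccc(OCc3ccccc3)cc1)[C@@H]1OC(C)(C)O[C@H]21)c1ccc(OCc2ccccc2)c(OCc2ccccc2)c1O)c1ccc(OCc2ccccc2)cc1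
F4 | step 15 | (1R)-1-[4-(benzyloxy)phenyl]-3-[3,4-bis(benzyloxy)-2-hydroxyphenyl]-3-LU-propan-1-ol, C-3 as in F3 | O[C@@H](c1ccc(OCc2ccccc2)cc1)C[C@@H](c1cc2c(c(OCc3ccccc3)c1OCc1ccccc1)O[C@H](c1ccc(OCc3ccccc3)cc1)[C@@H]1OC(C)(C)O[C@H]21)c1ccc(OCc2ccccc2)c(OCc2ccccc2)c1O
F5 | step 15 | 7,8-bis(benzyloxy)-2-[4-(benzyloxy)phenyl]-4-LU-chromane, 2,4-trans, configured as 25 | C(Oc1ccc([C@@H]2C[C@@H](c3cc4c(c(OCc5ccccc5)c3OCc3ccccc3)O[C@H](c3ccc(OCc5ccccc5)cc3)[C@@H]3OC(C)(C)O[C@H]43)c3ccc(OCc5ccccc5)c(OCc5ccccc5)c3O2)cc1)c1ccccc1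
F6 | step 15 | hexa-O-benzyl ether of 25 with free cis-3,4-diol | C(Oc1ccc([C@@H]2C[C@@H](c3cc4c(c(OCc5ccccc5)c3OCc3ccccc3)O[C@H](c3ccc(OCc5ccccc5)cc3)[C@H](O)[C@@H]4O)c3ccc(OCc5ccccc5)c(OCc5ccccc5)c3O2)cc1)c1ccccc1
F7 | step 12 | [4-(benzyloxy)phenyl]{(4R,5R)-5-[3,4-bis(benzyloxy)-5-bromo-2-hydroxyphenyl]-2,2-dimethyl-1,3-dioxolan-4-yl}methanone (ring stereocentres spatially as in 13) | O=C(c1ccc(OCc2ccccc2)cc1)[C@@H]1OC(C)(C)O[C@@H]1c1cc(Br)c(OCc2ccccc2)c(OCc2ccccc2)c1O
F8 | step 9 | (1R,2E)-1-[4-(benzyloxy)phenyl]-3-[3,4-bis(benzyloxy)-5-bromo-2-(tert-butyldimethylsilyloxy)phenyl]prop-2-en-1-ol | O[C@@H](c1ccc(OCc2ccccc2)cc1)/C=C/c1cc(Br)c(OCc2ccccc2)c(OCc2ccccc2)c1O[Si](C)(C)C(C)(C)C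
F9 | step 9 | erythro trans-epoxy alcohol from F8 (carbinol carbon as in F8) | O[C@@H](c1ccc(OCc2ccccc2)cc1)[C@@H]1O[C@H]1c1cc(Br)c(OCc2ccccc2)c(OCc2ccccc2)c1O[Si](C)(C)C(C)(C)C
F10 | step 9 | O-tert-butyldimethylsilyl ether of F9 | CC(C)(C)[Si](C)(C)O[C@@H](c1ccc(OCc2ccccc2)cc1)[C@@H]1O[C@H]1c1cc(Br)c(OCc2ccccc2)c(OCc2ccccc2)c1O[Si](C)(C)C(C)(C)C
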